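**Plan**
1. Numbering: carbons C1–C25 follow the target SMILES from the vinylic methyl (C1) to the carbinol carbon (C25); ring A = C3/C4/C5/C6/C8, ring B = C2/C3/C8/C9/C10/C11/C13/C25, ring C = C13/C14/C15/C23/C24/C25, ring D = C15/C17/C18/C19/C23.
2. Retrosynthetic cuts, in order: C1–C2 (methyl onto an enol triflate), C9–C10 (ring B, as an alkene by metathesis), C2–C3 (cyclopentenyllithium plus amide), C19–C20 (isopropyl onto an enol triflate), then C13–C25 and C15–C23 together, then C23=C24 (Wittig), C15–C17 (alkylation), C14–C15 (Claisen) and C10–C11 (conjugate addition).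
3. Enabling feature: in ring C the methylene C14 lies between C13 and C15, and the carbinol carbon C25 is 1,3 to C23. An oxo group at C14 (deleted later) therefore makes C15/C13 a 1,3-dinucleophile and C23=C24–C25(=O)–CO2Et a 1,3-dielectrophile whose ester carbon is C2. C15 and C23 are already linked through C17–C18–C19, so the first closure is 5-exo, and a carboxyl group on C15 (lost as CO2) fixes where the enolate forms.
4. Forward order: acyclic C10–C25 chain carrying C2, then rings D and C in one operation, deletion of O14, isopropyl at C19, ring A added at C2, ring B by metathesis, hydrogenation, C1 methyl last.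
5. Stereochemistry: C11 from an oxazolidinone-controlled conjugate addition. A silyloxy stereocentre at C19, from (R)-butane-1,2,4-triol acetonide, controls C23 and C15 and through the ring C13 and C25; it is then erased and C19 is reset by hydrogenation anti to the C16 methyl. C6 comes from (R)-pulegone, with C8 equilibrated trans to it. The C2=C3 geometry is enforced by ring B.

Key step: step 11

Remark: α/β refer to the faces of rings C/D, β being the face of the C16 methyl. C15 in 6 and 12–17 and C3 in 37 are epimer mixtures of no consequence, since both centres become planar later. TBS = tert-butyldimethylsilyl, TBDPS = tert-butyldiphenylsilyl, Tf = trifluoromethanesulfonyl, Ts = 4-methylbenzenesulfonyl, Tris = 2,4,6-triisopropylbenzenesulfonyl.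

Step 1
Reactants: 1 (S)-4-benzyl-1,3-oxazolidin-2-one; 2 (E)-but-2-enoyl chloride
Product: 3 (S)-4-benzyl-3-[(E)-but-2-enoyl]-1,3-oxazolidin-2-one
Conditions: n-BuLi, THF, −78 °C; then 2, −78 → 0 °C
Reagents that add atoms: none
Why: N-acylation of the lithiated oxazolidinone with an acid chloride is the standard way to mount the auxiliary and should leave the (E)-alkene untouched.

Step 2
Reactants: 3 (S)-4-benzyl-3-[(E)-but-2-enoyl]-1,3-oxazolidin-2-one
Product: 4 (S)-4-benzyl-3-[(3R)-3-methylpent-4-enoyl]-1,3-oxazolidin-2-one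
Conditions: CH2=CHMgBr, CuBr·SMe2 (cat.), THF, −78 → −30 °C; NH4Cl (aq)
Reagents that add atoms: vinylmagnesium bromide, C=C[Mg]Br
Why: copper-mediated conjugate addition to the magnesium-chelated s-cis N-enoyl imide should occur on the alkene face away from the benzyl group and so set C11 (auxiliary-controlled 1,4-addition).

Step 3
Reactants: 4 (S)-4-benzyl-3-[(3R)-3-methylpent-4-enoyl]-1,3-oxazolidin-2-one; 5 tert-butyl propanoate
Product: 6 tert-butyl (5R)-2,5-dimethyl-3-oxohept-6-enoate (C2 epimers)
Conditions: 5, LiN(i-Pr)2 (2.2 equiv), THF, −78 °C; then 4, −78 → −30 °C; AcOH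
Reagents that add atoms: none
Why: crossed Claisen condensation, in which the lithium ester enolate attacks the exocyclic imide carbonyl, should release the auxiliary and form the C14–C15 bond.

Step 4
Reactants: 7 (R)-2-(2,2-dimethyl-1,3-dioxolan-4-yl)ethanol
Product: 8 (R)-4-(2-iodoethyl)-2,2-dimethyl-1,3-dioxolane
Conditions: I2, PPh3, imidazole, CH2Cl2, 0 °C → rt
Reagents that add atoms: iodine, II
Why: Appel-type iodination of the primary alcohol should not disturb the acetal or the future C19 stereocentre.

Step 5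
Reactants: 8 (R)-4-(2-iodoethyl)-2,2-dimethyl-1,3-dioxolane
Product: 9 (R)-4-iodobutane-1,2-diol
Conditions: AcOH/H2O (4:1), 40 °C
Reagents that add atoms: none
Why: mild acid hydrolysis of the isopropylidene acetal should free the 1,2-diol while the primary iodide survives the non-basic medium.

Step 6
Reactants: 9 (R)-4-iodobutane-1,2-diol
Product: 11 (2R)-1-(tert-butyldimethylsilyloxy)-2-(tert-butyldiphenylsilyloxy)-4-iodobutane, via mono-silyl ether 10 (not isolated)
Conditions: TBSCl (1.05 equiv), imidazole, DMF, −20 °C; then TBDPSCl, DMAP (cat.), rt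
Reagents that add atoms: tert-butyldimethylsilyl chloride, CC(C)(C)[Si](C)(C)Cl; tert-butyldiphenylsilyl chloride, CC(C)(C)[Si](Cl)(c1ccccc1)c1ccccc1
Why: sequential silylation should discriminate the primary from the secondary hydroxyl on steric grounds, placing the labile TBS group on the C23 oxygen and the acid-stable TBDPS group on the C19 oxygen.

Step 7
Reactants: 6 tert-butyl (5R)-2,5-dimethyl-3-oxohept-6-enoate; 11 (2R)-1-(tert-butyldimethylsilyloxy)-2-(tert-butyldiphenylsilyloxy)-4-iodobutane
Product: 12 tert-butyl (5R)-2-[(3R)-4-(tert-butyldimethylsilyloxy)-3-(tert-butyldiphenylsilyloxy)butyl]-2,5-dimethyl-3-oxohept-6-enoate (C2 epimers)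
Conditions: NaH, DMF, 0 °C; then 11, 45 °C
Reagents that add atoms: none
Why: C-alkylation of the sodium enolate of an α-methyl β-keto ester with a primary iodide is reliable and forms the C15–C17 bond, the ester group securing reaction at C15 and not at C13.

Step 8
Reactants: 12 bis-silyl ether of step 7
Product: 13 tert-butyl (5R)-2-[(3R)-3-(tert-butyldiphenylsilyloxy)-4-hydroxybutyl]-2,5-dimethyl-3-oxohept-6-enoate (C2 epimers)
Conditions: HF·pyridine, pyridine, THF, 0 °C
Reagents that add atoms: none
Why: buffered fluoride should cleave the primary TBS ether much faster than the hindered secondary TBDPS ether (selective desilylation).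

Step 9
Reactants: 13 primary alcohol of step 8
Product: 14 tert-butyl (5R)-2-[(3R)-3-(tert-butyldiphenylsilyloxy)-4-oxobutyl]-2,5-dimethyl-3-oxohept-6-enoate (C2 epimers)
Conditions: Dess–Martin periodinane, NaHCO3, CH2Cl2, 0 °C → rt
Reagents that add atoms: none
Why: buffered Dess–Martin oxidation should give the α-silyloxy aldehyde without epimerising C19.

Step 10
Reactants: 14 aldehyde of step 9; 15 ethyl 2-oxo-3-(triphenyl-λ5-phosphanylidene)propanoate
Product: 16 ethyl (3E,5R,11R)-8-(tert-butoxycarbonyl)-5-(tert-butyldiphenylsilyloxy)-8,11-dimethyl-2,9-dioxotrideca-3,12-dienoate (C8 epimers; C8 = C15)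
Conditions: PhMe, 40 °C
Reagents that add atoms: none
Why: Wittig olefination with the stabilised acyl ylide should give the (E)-2-oxo-3-enoate under neutral conditions that leave the C19 centre and the ketone untouched.

Step 11
Reactants: 16 keto diester of step 10
Product: 19 ethyl 25α-hydroxy-14-oxo-19α-(tert-butyldiphenylsilyloxy)-13α-[(S)-but-3-en-2-yl]-15β-methyl-trans-C/D-hydrindane-25β-carboxylate (target numbering), via beta-keto acid 17 (not isolated), via Michael adduct 18 (not isolated)
Conditions: TFA, CH2Cl2, 0 °C; evaporate; Et3N (0.3 equiv), PhMe, 45 °C; then DBU, LiCl, 0 °C → rt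
Reagents that add atoms: none
Why: Proposed new method: acidolysis of the tert-butyl ester unmasks the C15 carboxylic acid 17, whose amine-promoted loss of CO2 delivers the enol(ate) only at C15; this adds 5-exo-trig to C23 of the (E)-2-oxo-3-enoate (ring D, adduct 18), after which DBU/LiCl enolises C13, now the only enolisable position of the C14 ketone, for a 6-(enolexo)-exo-trig aldol onto the C25 keto group (ring C). The closest known reaction types are decarboxylative Michael additions of β-keto acids, internal Michael closures of keto enoates to trans-1,2-disubstituted cyclopentanes, and Michael/aldol [3+3] annulations of ketones with 2-oxo-3-enoates. C23 is controlled by the adjacent C19 stereocentre, whose bulky silyloxy group avoids the position eclipsing C24 so that C24 ends trans to it, and C15 is set in the same transition state with the larger C14 acyl arm trans to the C24 chain and the methyl cis. C13 and C25 follow from a chair, lithium-bridged and reversible aldol closure that puts the C11 side chain and the ester equatorial and the C25 oxygen axial and gauche to C14, which on the trans-disposed cyclopentane gives the trans-fused hydrindane. The step needs donor regioselectivity (C15 before C13), secured by the carboxyl group that is lost, and preservation of the base-labile γ-centre C19, secured by running the Michael stage with triethylamine only and adding the stronger base after C23 has become sp3.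

Step 12
Reactants: 19 aldol product of step 11
Product: 21 ethyl 25α-hydroxy-19α-(tert-butyldiphenylsilyloxy)-13α-[(S)-but-3-en-2-yl]-15β-methyl-trans-C/D-hydrindane-25β-carboxylate (C14 = CH2), via tosylhydrazone 20 (not isolated)
Conditions: TsNHNH2, EtOH, 70 °C; then catecholborane, CHCl3, 0 °C; NaOAc·3H2O, 60 °C
Reagents that add atoms: none
Why: reduction of the tosylhydrazone to a diazene that loses N2 should delete the C14 oxygen under non-basic conditions that avoid retro-aldol cleavage of the β-hydroxy ketone (tosylhydrazone deoxygenation).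

Step 13
Reactants: 21 deoxygenated ester of step 12
Product: 22 ethyl 19α,25α-dihydroxy-13α-[(S)-but-3-en-2-yl]-15β-methyl-trans-C/D-hydrindane-25β-carboxylate
Conditions: Bu4NF, THF, rt → 40 °C; NH4Cl (aq)
Reagents that add atoms: none
Why: fluoride-mediated desilylation should free the C19 hydroxyl, and no retro-aldol path remains once C14 is a methylene.

Step 14
Reactants: 22 diol of step 13
Product: 23 ethyl 25α-hydroxy-19-oxo-13α-[(S)-but-3-en-2-yl]-15β-methyl-trans-C/D-hydrindane-25β-carboxylate
Conditions: Dess–Martin periodinane, NaHCO3, CH2Cl2, 0 °C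
Reagents that add atoms: none
Why: the secondary alcohol should be oxidised while the tertiary C25 hydroxyl is inert, and the buffered neutral medium should keep the C23 centre next to the new ketone from epimerising (Dess–Martin oxidation).

Step 15
Reactants: 23 C19 ketone of step 14
Product: 24 ethyl 25α-hydroxy-19-(trifluoromethanesulfonyloxy)-13α-[(S)-but-3-en-2-yl]-15β-methyl-trans-C/D-hydrind-18-ene-25β-carboxylate
Conditions: KN(SiMe3)2 (2.2 equiv), THF, −78 °C; then PhNTf2, −78 → −20 °C
Reagents that add atoms: N-phenylbis(trifluoromethanesulfonimide), O=S(=O)(N(c1ccccc1)S(=O)(=O)C(F)(F)F)C(F)(F)F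
Why: kinetic deprotonation should take place at the C18 methylene and not at the ring-fusion methine C23, so O-triflation gives the C18=C19 enol triflate with C23 intact (enol triflate formation).

Step 16
Reactants: 24 enol triflate of step 15
Product: 25 ethyl 25α-hydroxy-19-isopropyl-13α-[(S)-but-3-en-2-yl]-15β-methyl-trans-C/D-hydrind-18-ene-25β-carboxylate
Conditions: i-PrZnBr, Pd(dppf)Cl2 (cat.), THF, 50 °C
Reagents that add atoms: isopropylzinc bromide, CC(C)[Zn]Br
Why: Negishi coupling of an alkenyl triflate with a secondary alkylzinc halide under a wide-bite-angle diphosphine should install C20–C22 without isomerisation to n-propyl and should tolerate the ester.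

Step 17
Reactants: 25 ester of step 16
Product: 26 N-methoxy-N-methyl amide of 25 (Weinreb amide at C2)
Conditions: MeNHOMe·HCl, i-PrMgCl, THF, −20 → 0 °C
Reagents that add atoms: N,O-dimethylhydroxylamine hydrochloride, Cl.CNOC
Why: aminolysis of the ester by the chloromagnesium amide should give the Weinreb amide, which allows a single acyl substitution at C2 in step 23.

Step 18
Reactants: 27 (R)-pulegone
Product: 29 methyl (1S,2R)-2-methyl-5-(propan-2-ylidene)cyclopentane-1-carboxylate, via pulegone dibromide 28 (not isolated)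
Conditions: Br2, NaHCO3, Et2O, −10 °C; then NaOMe, MeOH, reflux
Reagents that add atoms: sodium methoxide, [Na+].[O-]C
Why: Favorskii rearrangement of the dibromide contracts the ring to the ring A cyclopentane, C6 coming unchanged from pulegone and prolonged methoxide treatment equilibrating C8 to the trans ester.

Step 19
Reactants: 29 methyl trans-pulegenate
Product: 30 (1S,2R)-2-methyl-5-(propan-2-ylidene)cyclopentane-1-carbaldehyde
Conditions: i-Bu2AlH, CH2Cl2, −78 °C
Reagents that add atoms: none
Why: low-temperature partial reduction of the ester through a stable tetrahedral aluminate should stop at the aldehyde.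

Step 20
Reactants: 30 aldehyde of step 19
Product: 31 (2S,3R)-3-methyl-1-(propan-2-ylidene)-2-vinylcyclopentane
Conditions: Ph3PCH3Br, KOt-Bu, THF, 0 °C; then 30, −78 → 0 °C
Reagents that add atoms: methyltriphenylphosphonium bromide, [Br-].C[P+](c1ccccc1)(c1ccccc1)c1ccccc1
Why: Wittig methylenation at low temperature should convert the aldehyde into the C9 vinyl group before the α-centre C8 can epimerise.

Step 21
Reactants: 31 diene of step 20
Product: 32 (2S,3R)-3-methyl-2-vinylcyclopentan-1-one
Conditions: O3 (1.0 equiv, Sudan Red 7B end point), CH2Cl2/MeOH, −78 °C; then Me2S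
Reagents that add atoms: ozone, [O-][O+]=O
Why: ozone reacts much faster with the electron-rich tetrasubstituted alkene than with the monosubstituted vinyl group, so titrated ozonolysis should unmask the C3 ketone selectively.

Step 22
Reactants: 32 vinyl ketone of step 21
Product: 33 2,4,6-triisopropylbenzenesulfonylhydrazone of (2S,3R)-3-methyl-2-vinylcyclopentan-1-one
Conditions: TrisNHNH2, THF, rt
Reagents that add atoms: 2,4,6-triisopropylbenzenesulfonyl hydrazide, CC(C)c1cc(C(C)C)c(S(=O)(=O)NN)c(C(C)C)c1
Why: hydrazone condensation proceeds at room temperature without added acid or base, which should keep the β,γ-unsaturated ketone from moving into conjugation.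

Step 23
Reactants: 33 trisylhydrazone of step 22; 26 Weinreb amide of step 17
Product: 35 C2 ketone joining ring A to rings C/D: [(4R,5S)-4-methyl-5-vinylcyclopent-1-en-1-yl] ketone of the 25α-hydroxy-19-isopropyl-Δ18-hydrindane bearing the 13α-(S)-but-3-en-2-yl group, via alkenyllithium 34 (not isolated)
Conditions: 33, n-BuLi (2.1 equiv), THF, −78 → 0 °C; then 26 (as lithium alkoxide, n-BuLi 1.0 equiv), −78 → 0 °C
Reagents that add atoms: none
Why: the Shapiro reaction of the (E)-hydrazone should deprotonate the C4 methylene syn to the sulfonamide and give the C3=C4 alkenyllithium, which adds once to the Weinreb amide to form the C2–C3 bond.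

Step 24
Reactants: 35 dienyl ketone of step 23
Product: 36 tetracyclic 2-oxo-3,9(Z),18-triene (ring B closed; 25α-hydroxy; 19-isopropyl)
Conditions: second-generation Grubbs catalyst (10 mol%), PhMe, 80 °C, 2 mM
Reagents that add atoms: none
Why: ring-closing metathesis of the two monosubstituted alkenes should form the cis C9=C10 bond of ring B, the trans-diequatorial arms on C13 and C25 and the s-cis enone holding C8 and C11 close.

Step 25
Reactants: 36 trienone of step 24
Product: 37 saturated 2-oxo tetracycle (25α-hydroxy; 19β-isopropyl; C3 epimers)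
Conditions: H2 (4 atm), [Ir(cod)(PCy3)(py)]PF6 (cat.), CH2Cl2, rt
Reagents that add atoms: none
Why: homogeneous hydrogenation should saturate the cyclooctene, the enone C3=C4 bond and the hindered C18=C19 bond in one pass, hydrogen reaching C19 from the α face away from the C16 methyl so that the isopropyl group ends β (catalytic hydrogenation under steric control).

Step 26
Reactants: 37 α-hydroxy ketone of step 25
Product: 38 C2 enol triflate (C2=C3 tetrasubstituted alkene in ring B; 25α-hydroxy)
Conditions: KN(SiMe3)2 (2.2 equiv), THF, −78 °C; then PhNTf2, −78 → 0 °C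
Reagents that add atoms: N-phenylbis(trifluoromethanesulfonimide), O=S(=O)(N(c1ccccc1)S(=O)(=O)C(F)(F)F)C(F)(F)F
Why: because C25 is fully substituted the ketone can enolise only toward C3, so O-triflation should give the C2=C3 enol triflate with the geometry fixed by ring B (enol triflate formation).

Step 27
Reactants: 38 enol triflate of step 26
Product: 39 target
Conditions: MeMgBr, Fe(acac)3 (cat.), THF/NMP, −30 → 0 °C
Reagents that add atoms: methylmagnesium bromide, C[Mg]Br
Why: iron-catalysed cross-coupling of the alkenyl triflate with the methyl Grignard reagent should replace the triflate by the C1 methyl without moving the double bond, the magnesium alkoxide of the C25 hydroxyl being tolerated (Kumada-type coupling).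

**Compound list**
1 | (S)-4-benzyl-1,3-oxazolidin-2-one | O=C1N[C@@H](Cc2ccccc2)CO1 | starting material
2 | (E)-but-2-enoyl chloride | C/C=C/C(Cl)=O | starting material
3 | (S)-4-benzyl-3-[(E)-but-2-enoyl]-1,3-oxazolidin-2-one | C/C=C/C(=O)N1[C@@H](Cc2ccccc2)COC1=O | intermediate
4 | (S)-4-benzyl-3-[(3R)-3-methylpent-4-enoyl]-1,3-oxazolidin-2-one | C=C[C@H](C)CC(=O)N1[C@@H](Cc2ccccc2)COC1=O | intermediate
5 | tert-butyl propanoate | CCC(=O)OC(C)(C)C | starting material
6 | tert-butyl (5R)-2,5-dimethyl-3-oxohept-6-enoate (C2 epimers) | C=C[C@H](C)CC(=O)C(C)C(=O)OC(C)(C)C | intermediate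
7 | (R)-2-(2,2-dimethyl-1,3-dioxolan-4-yl)ethanol | OCC[C@@H]1COC(C)(C)O1 | starting material
8 | (R)-4-(2-iodoethyl)-2,2-dimethyl-1,3-dioxolane | ICC[C@@H]1COC(C)(C)O1 | intermediate
9 | (R)-4-iodobutane-1,2-diol | ICC[C@@H](O)CO | intermediate
10 | (R)-1-(tert-butyldimethylsilyloxy)-4-iodobutan-2-ol | ICC[C@@H](O)CO[Si](C)(C)C(C)(C)C | intermediate
11 | (2R)-1-(tert-butyldimethylsilyloxy)-2-(tert-butyldiphenylsilyloxy)-4-iodobutane | ICC[C@@H](O[Si](c1ccccc1)(c1ccccc1)C(C)(C)C)CO[Si](C)(C)C(C)(C)C | intermediate
12 | tert-butyl (5R)-2-[(3R)-4-(tert-butyldimethylsilyloxy)-3-(tert-butyldiphenylsilyloxy)butyl]-2,5-dimethyl-3-oxohept-6-enoate (C2 epimers) | C=C[C@H](C)CC(=O)C(C)(C(=O)OC(C)(C)C)CC[C@@H](O[Si](c1ccccc1)(c1ccccc1)C(C)(C)C)CO[Si](C)(C)C(C)(C)C | intermediate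
13 | tert-butyl (5R)-2-[(3R)-3-(tert-butyldiphenylsilyloxy)-4-hydroxybutyl]-2,5-dimethyl-3-oxohept-6-enoate (C2 epimers) | C=C[C@H](C)CC(=O)C(C)(C(=O)OC(C)(C)C)CC[C@@H](O[Si](c1ccccc1)(c1ccccc1)C(C)(C)C)CO | intermediate
14 | tert-butyl (5R)-2-[(3R)-3-(tert-butyldiphenylsilyloxy)-4-oxobutyl]-2,5-dimethyl-3-oxohept-6-enoate (C2 epimers) | C=C[C@H](C)CC(=O)C(C)(C(=O)OC(C)(C)C)CC[C@@H](O[Si](c1ccccc1)(c1ccccc1)C(C)(C)C)C=O | intermediate
15 | ethyl 2-oxo-3-(triphenyl-λ5-phosphanylidene)propanoate | CCOC(=O)C(=O)C=P(c1ccccc1)(c1ccccc1)c1ccccc1 | starting material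
16 | ethyl (3E,5R,11R)-8-(tert-butoxycarbonyl)-5-(tert-butyldiphenylsilyloxy)-8,11-dimethyl-2,9-dioxotrideca-3,12-dienoate (C8 epimers) | C=C[C@H](C)CC(=O)C(C)(C(=O)OC(C)(C)C)CC[C@@H](O[Si](c1ccccc1)(c1ccccc1)C(C)(C)C)/C=C/C(=O)C(=O)OCC | intermediate
17 | β-keto acid: the 8-carboxylic acid corresponding to tert-butyl ester 16 (C8 epimers) | C=C[C@H](C)CC(=O)C(C)(C(=O)O)CC[C@@H](O[Si](c1ccccc1)(c1ccccc1)C(C)(C)C)/C=C/C(=O)C(=O)OCC | intermediate
18 | ethyl 3-[(1R,2S,5R)-5-(tert-butyldiphenylsilyloxy)-2-methyl-2-[(3R)-3-methylpent-4-enoyl]cyclopentyl]-2-oxopropanoate | C=C[C@H](C)CC(=O)[C@@]1(C)CC[C@@H](O[Si](c2ccccc2)(c2ccccc2)C(C)(C)C)[C@@H]1CC(=O)C(=O)OCC | intermediate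
19 | ethyl 25α-hydroxy-14-oxo-19α-(tert-butyldiphenylsilyloxy)-13α-[(S)-but-3-en-2-yl]-15β-methyl-trans-C/D-hydrindane-25β-carboxylate (13β-H, 23α-H) | C=C[C@H](C)[C@H]1C(=O)[C@@]2(C)CC[C@@H](O[Si](c3ccccc3)(c3ccccc3)C(C)(C)C)[C@@H]2C[C@]1(O)C(=O)OCC | intermediate
20 | 14-(4-methylbenzenesulfonyl)hydrazone of 19 | C=C[C@H](C)[C@H]1C(=NNS(=O)(=O)c3ccc(C)cc3)[C@@]2(C)CC[C@@H](O[Si](c3ccccc3)(c3ccccc3)C(C)(C)C)[C@@H]2C[C@]1(O)C(=O)OCC | intermediate
21 | ethyl 25α-hydroxy-19α-(tert-butyldiphenylsilyloxy)-13α-[(S)-but-3-en-2-yl]-15β-methyl-trans-C/D-hydrindane-25β-carboxylate (C14 = CH2) | C=C[C@H](C)[C@H]1C[C@@]2(C)CC[C@@H](O[Si](c3ccccc3)(c3ccccc3)C(C)(C)C)[C@@H]2C[C@]1(O)C(=O)OCC | intermediate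
22 | ethyl 19α,25α-dihydroxy-13α-[(S)-but-3-en-2-yl]-15β-methyl-trans-C/D-hydrindane-25β-carboxylate | C=C[C@H](C)[C@H]1C[C@@]2(C)CC[C@@H](O)[C@@H]2C[C@]1(O)C(=O)OCC | intermediate
23 | ethyl 25α-hydroxy-19-oxo-13α-[(S)-but-3-en-2-yl]-15β-methyl-trans-C/D-hydrindane-25β-carboxylate | C=C[C@H](C)[C@H]1C[C@@]2(C)CCC(=O)[C@@H]2C[C@]1(O)C(=O)OCC | intermediate
24 | ethyl 25α-hydroxy-19-(trifluoromethanesulfonyloxy)-13α-[(S)-but-3-en-2-yl]-15β-methyl-trans-C/D-hydrind-18-ene-25β-carboxylate | C=C[C@H](C)[C@H]1C[C@@]2(C)CC=C(OS(=O)(=O)C(F)(F)F)[C@@H]2C[C@]1(O)C(=O)OCC | intermediate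
25 | ethyl 25α-hydroxy-19-isopropyl-13α-[(S)-but-3-en-2-yl]-15β-methyl-trans-C/D-hydrind-18-ene-25β-carboxylate | C=C[C@H](C)[C@H]1C[C@@]2(C)CC=C(C(C)C)[C@@H]2C[C@]1(O)C(=O)OCC | intermediate
26 | N-methoxy-N-methyl amide corresponding to ester 25 | C=C[C@H](C)[C@H]1C[C@@]2(C)CC=C(C(C)C)[C@@H]2C[C@]1(O)C(=O)N(C)OC | intermediate
27 | (R)-pulegone, (5R)-5-methyl-2-(propan-2-ylidene)cyclohexan-1-one | C[C@@H]1CCC(=C(C)C)C(=O)C1 | starting material
28 | pulegone dibromide, (5R)-2-bromo-2-(2-bromopropan-2-yl)-5-methylcyclohexan-1-one (C2 epimers) | C[C@@H]1CCC(Br)(C(C)(C)Br)C(=O)C1 | intermediate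
29 | methyl (1S,2R)-2-methyl-5-(propan-2-ylidene)cyclopentane-1-carboxylate (ester trans to methyl) | CC(C)=C1CC[C@@H](C)[C@@H]1C(=O)OC | intermediate
30 | (1S,2R)-2-methyl-5-(propan-2-ylidene)cyclopentane-1-carbaldehyde | CC(C)=C1CC[C@@H](C)[C@@H]1C=O | intermediate
31 | (2S,3R)-3-methyl-1-(propan-2-ylidene)-2-vinylcyclopentane | CC(C)=C1CC[C@@H](C)[C@@H]1C=C | intermediate
32 | (2S,3R)-3-methyl-2-vinylcyclopentan-1-one | O=C1CC[C@@H](C)[C@@H]1C=C | intermediate
33 | 2,4,6-triisopropylbenzenesulfonylhydrazone of 32 | CC(C)c1cc(C(C)C)c(S(=O)(=O)NN=C2CC[C@@H](C)[C@@H]2C=C)c(C(C)C)c1 | intermediate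
34 | [(4R,5S)-4-methyl-5-vinylcyclopent-1-en-1-yl]lithium | [Li]C1=CC[C@@H](C)[C@@H]1C=C | intermediate
35 | C2 ketone: [(4R,5S)-4-methyl-5-vinylcyclopent-1-en-1-yl] ketone of the 25α-hydroxy-19-isopropyl-Δ18-trans-hydrindane bearing the 13α-(S)-but-3-en-2-yl group | C=C[C@H](C)[C@H]1C[C@@]2(C)CC=C(C(C)C)[C@@H]2C[C@]1(O)C(=O)C3=CC[C@@H](C)[C@@H]3C=C | intermediate
36 | tetracyclic 2-oxo-3,9(Z),18-triene with the target skeleton (25α-hydroxy, 19-isopropyl) | O=C1C2=CC[C@@H](C)[C@@H]2/C=C\[C@H](C)[C@H]2C[C@@]3(C)CC=C(C(C)C)[C@@H]3C[C@]12O | intermediate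
37 | 2-oxo tetracycle, fully saturated (25α-hydroxy, 19β-isopropyl, C3 epimers) | O=C1C2CC[C@@H](C)[C@@H]2CC[C@H](C)[C@H]2C[C@@]3(C)CC[C@H](C(C)C)[C@@H]3C[C@]12O | intermediate
38 | C2 enol triflate of 37 (C2=C3 alkene in ring B) | O=S(=O)(O/C1=C2\CC[C@@H](C)[C@@H]2CC[C@H](C)[C@H]2C[C@@]3(C)CC[C@H](C(C)C)[C@@H]3C[C@]12O)C(F)(F)F | intermediate
39 | target | C/C1=C2\CC[C@@H](C)[C@@H]2CC[C@H](C)[C@H]2C[C@@]3(C)CC[C@H](C(C)C)[C@@H]3C[C@]12O | target

**Count and risks**
Total steps: 27. Longest linear sequence: 19 steps (steps 1–3, 7–17 and 23–27); the iodide (steps 4–6) and ring A (steps 18–22) are side branches.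

Steps most likely to fail:

1. Step 11 (proposed new method). The C15 enol(ate) may ketonise before it reaches C23. Vinylogous enolisation at C19 of the 2-oxo-3-enoate may erode the stereocontrol. The Michael stage may close to the cis-disposed cyclopentane, and the keto ester may undergo intermolecular aldol reaction. Fallback with known chemistry, setting out from 16: TFA followed by warming in toluene without base gives, by dealkylative decarboxylation of the tert-butyl β-keto ester, the isolable α-methyl ketone F1. This is then closed under Brønsted-acid enol catalysis (camphorsulfonic acid, PhMe, 50 °C), the acid-mediated Michael/aldol annulation. Here the more substituted C15 enol is the reacting tautomer and C19–H is never removed by base. The fallback returns to the route at 19.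

2. Step 12. Condensation at the C14 carbonyl, flanked by a quaternary and a tertiary carbon, may be incomplete, and forcing it may cause retro-aldol cleavage or dehydration of the β-hydroxy ketone. Fallback, setting out from 19: hydroxyl-directed reduction with Me4NBH(OAc)3 (MeCN/AcOH, −20 °C) gives the C14 alcohol F2. Its secondary hydroxyl alone is acylated with phenyl chlorothionoformate (pyridine, DMAP) to the phenyl thionocarbonate F3. Barton–McCombie deoxygenation (Bu3SnH, AIBN, PhMe, 90 °C) then returns to the route at 21.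

3. Step 24. Intermolecular metathesis may outrun closure of the eight-membered ring, alkene migration may shorten the tether, and the conjugated C2 carbonyl may hold the substrate in an unproductive s-trans conformation. Fallback, setting out from 35: Luche reduction (NaBH4, CeCl3·7H2O, MeOH, −40 °C) gives the allylic alcohol F4. Ring B is then closed by metathesis at the carbinol oxidation level, where C2 is tetrahedral, to give the cyclooctene diol F5. MnO2 (CH2Cl2) re-oxidises the allylic alcohol and returns to the route at 36.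

Further compounds
F1 | step 11 | ethyl (3E,5R,11R)-5-(tert-butyldiphenylsilyloxy)-8,11-dimethyl-2,9-dioxotrideca-3,12-dienoate (C8 epimers) | C=C[C@H](C)CC(=O)C(C)CC[C@@H](O[Si](c1ccccc1)(c1ccccc1)C(C)(C)C)/C=C/C(=O)C(=O)OCC
F2 | step 12 | C14 alcohol corresponding to ketone 19 (C14 epimers) | C=C[C@H](C)[C@H]1C(O)[C@@]2(C)CC[C@@H](O[Si](c3ccccc3)(c3ccccc3)C(C)(C)C)[C@@H]2C[C@]1(O)C(=O)OCC
F3 | step 12 | O-phenyl thionocarbonate of the C14 hydroxyl of F2 | C=C[C@H](C)[C@H]1C(OC(=S)Oc3ccccc3)[C@@]2(C)CC[C@@H](O[Si](c3ccccc3)(c3ccccc3)C(C)(C)C)[C@@H]2C[C@]1(O)C(=O)OCC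
F4 | step 24 | C2 allylic alcohol corresponding to ketone 35 (C2 epimers) | C=C[C@H](C)[C@H]1C[C@@]2(C)CC=C(C(C)C)[C@@H]2C[C@]1(O)C(O)C3=CC[C@@H](C)[C@@H]3C=C
F5 | step 24 | C2 alcohol corresponding to trienone 36 (ring B closed, C2 epimers) | OC1C2=CC[C@@H](C)[C@@H]2/C=C\[C@H](C)[C@H]2C[C@@]3(C)CC=C(C(C)C)[C@@H]3C[C@]12O
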